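**Retrosynthetic overview**

1. Cathafuran C ⇐ MOM removal, decarboxylative aldol aromatisation of the central benzene ring and retro-Knoevenagel/oxa-6π of the 2H-pyran ⇐ a 4-hydroxy-2-pyrone whose 6-side chain carries the prenyl group and a benzofuran-2-yl ketone, plus 3-methylbut-2-enal.
2. That pyrone ⇐ C-acylation of the dianion of 4-hydroxy-6-(4-methylpent-3-enyl)-2-pyrone with ethyl 6-(methoxymethoxy)benzofuran-2-carboxylate.
3. Prenylated pyrone ⇐ triacetic acid lactone + prenyl bromide; benzofuran ester ⇐ 2,4-dihydroxybenzaldehyde + ethyl bromoacetate.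
4. Ring order: furan ring first (step 3); then, in one flask in step 5, the 2H-pyran ring followed by the central benzene ring. Ring A of the benzofuran and the 2-pyrone are bought; pyrone C3–C6 become four of the six arene carbons.
5. Regiocontrol: pyrone C3 is the only carbon that can condense with the enal, so the pyran is fixed next to the future aryl-bearing carbon before the benzene ring exists.

Assumption: the target SMILES holds no stereocentre and no E/Z-variable double bond, so it is achiral and needs no stereocontrol; the one labile stereocentre of 9 and 11 is racemic and disappears on aromatisation.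

**Route**

Step 1
Reactants: 1 4-hydroxy-6-methyl-2H-pyran-2-one (triacetic acid lactone); 2 1-bromo-3-methylbut-2-ene (prenyl bromide)
Product: 3 4-hydroxy-6-(4-methylpent-3-en-1-yl)-2H-pyran-2-one
Conditions: LiN(iPr)2 (2.2 equiv), THF, −78 °C; then 2 (1.1 equiv), −78 → 0 °C; aq. HCl
Reagents that add atoms: none
Why: γ-Alkylation of a pyrone dianion, in which the second, least stabilised carbanion on the 6-methyl group is the most nucleophilic site and displaces the primary allylic bromide by SN2, so only the side chain grows and no stereocentre is formed.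

Step 2
Reactants: 4 2,4-dihydroxybenzaldehyde
Product: 5 2-hydroxy-4-(methoxymethoxy)benzaldehyde
Conditions: MOMCl (1.05 equiv), K2CO3, acetone, 0 °C → rt
Reagents that add atoms: chloromethyl methyl ether (MOMCl), COCCl
Why: Williamson-type O-alkylation (MOM protection) that takes the more acidic 4-OH, because the 2-OH is held in a hydrogen bond to the aldehyde.

Step 3
Reactants: 5 2-hydroxy-4-(methoxymethoxy)benzaldehyde; 6 ethyl bromoacetate
Product: 8 ethyl 6-(methoxymethoxy)-1-benzofuran-2-carboxylate, via phenoxyacetate 7 (not isolated)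
Conditions: K2CO3, DMF, rt then 110 °C
Reagents that add atoms: none
Why: O-alkylation of the free ortho-phenol followed by intramolecular aldol condensation of the ester-activated methylene onto the aldehyde and dehydration (Rap–Stoermer-type benzofuran synthesis) closes the furan ring.

Step 4
Reactants: 3 4-hydroxy-6-(4-methylpent-3-en-1-yl)-2H-pyran-2-one; 8 ethyl 6-(methoxymethoxy)-1-benzofuran-2-carboxylate
Product: 9 4-hydroxy-6-{1-[6-(methoxymethoxy)-1-benzofuran-2-yl]-5-methyl-1-oxohex-4-en-2-yl}-2H-pyran-2-one (racemic)
Conditions: 3 (2 equiv), LiN(iPr)2 (4.1 equiv), THF, −78 °C; then 8 (1 equiv), −78 → −20 °C; AcOH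
Reagents that add atoms: none
Why: Claisen-type C-acylation of a pyrone dianion (Harris acylation), in which the side-chain carbanion attacks the heteroaryl ester and the more acidic product is deprotonated by excess dianion so that no second addition occurs; the new stereocentre is acidic, left racemic and destroyed in step 5.

Step 5
Reactants: 9 4-hydroxy-6-{1-[6-(methoxymethoxy)-1-benzofuran-2-yl]-5-methyl-1-oxohex-4-en-2-yl}-2H-pyran-2-one; 10 3-methylbut-2-enal
Product: 13 5-(6-hydroxy-1-benzofuran-2-yl)-2,2-dimethyl-6-(3-methylbut-2-en-1-yl)-2H-chromen-7-ol (Cathafuran C), via pyranopyranone ketone 11 (not isolated), via MOM ether 12 (not isolated)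
Conditions: 10 (1.5 equiv), ethylenediammonium diacetate (10 mol %), EtOH, 70 °C; then aq. KOH (8 equiv), 70 °C; then HCl to ca. 2 M, 50 °C
Reagents that add atoms: none
Why: Proposed new method: amine-catalysed Knoevenagel condensation of 10 at pyrone C3 (the only carbon that can form an alkylidene) and oxa-6π electrocyclisation onto the 4-oxygen close the 2H-pyran (known formal [3+3] annulation), then hydroxide opens the enol lactone and the resulting vinylogous enolate attacks the side-chain aryl ketone through the former pyrone C3 in a six-ring aldol, after which loss of water and of CO2 from the quaternary carbon aromatises the central ring (closest known reaction type: base-mediated aldol aromatisation of tetraketide pyrones such as tetraacetic acid lactone to orsellinic acid, here ending in decarboxylation), and the acid stage cleaves the MOM acetal, leaving no stereocentre.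

**Compound list**

1 | 4-hydroxy-6-methyl-2H-pyran-2-one | CC1=CC(O)=CC(=O)O1 | starting material
2 | 1-bromo-3-methylbut-2-ene | CC(C)=CCBr | starting material
3 | 4-hydroxy-6-(4-methylpent-3-en-1-yl)-2H-pyran-2-one | CC(C)=CCCC1=CC(O)=CC(=O)O1 | intermediate
4 | 2,4-dihydroxybenzaldehyde | O=Cc1ccc(O)cc1O | starting material
5 | 2-hydroxy-4-(methoxymethoxy)benzaldehyde | COCOc1ccc(C=O)c(O)c1 | intermediate
6 | ethyl bromoacetate | CCOC(=O)CBr | starting material
7 | ethyl 2-[2-formyl-5-(methoxymethoxy)phenoxy]acetate | CCOC(=O)COc1cc(OCOC)ccc1C=O | intermediate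
8 | ethyl 6-(methoxymethoxy)-1-benzofuran-2-carboxylate | CCOC(=O)c1cc2ccc(OCOC)cc2o1 | intermediate
9 | 4-hydroxy-6-{1-[6-(methoxymethoxy)-1-benzofuran-2-yl]-5-methyl-1-oxohex-4-en-2-yl}-2H-pyran-2-one (racemic) | COCOc1ccc2cc(C(=O)C(CC=C(C)C)C3=CC(O)=CC(=O)O3)oc2c1 | intermediate
10 | 3-methylbut-2-enal | CC(C)=CC=O | starting material
11 | 2,2-dimethyl-7-{1-[6-(methoxymethoxy)-1-benzofuran-2-yl]-5-methyl-1-oxohex-4-en-2-yl}-2H,5H-pyrano[4,3-b]pyran-5-one (racemic) | COCOc1ccc2cc(C(=O)C(CC=C(C)C)C3=CC4=C(C=CC(C)(C)O4)C(=O)O3)oc2c1 | intermediate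
12 | 5-[6-(methoxymethoxy)-1-benzofuran-2-yl]-2,2-dimethyl-6-(3-methylbut-2-en-1-yl)-2H-chromen-7-ol | CC(C)=CCc1c(O)cc2c(c1-c1cc3ccc(OCOC)cc3o1)C=CC(C)(C)O2 | intermediate
13 | 5-(6-hydroxy-1-benzofuran-2-yl)-2,2-dimethyl-6-(3-methylbut-2-en-1-yl)-2H-chromen-7-ol (Cathafuran C) | CC(C)=CCc1c(O)cc2c(c1-c1cc3ccc(O)cc3o1)C=CC(C)(C)O2 | target

**Step count and risks**

Total: 5 steps. Longest linear sequence: 4 steps (4 → 5 → 8 → 9 → 13).

Most likely to fail, first: step 5. Hydroxide may cleave the aryl ketone (retro-Claisen) or reverse the Knoevenagel step before the aldol at the fully substituted carbon closes the ring, and the acid stage can cyclise the ortho-prenyl phenol if overrun. The fallback sets out from 3 and 8, makes the lactone carbonyl itself the aryl-bearing arene carbon, and returns at 12: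
- 3 is condensed with 10 under the same amine catalysis to give 2,2-dimethyl-7-(4-methylpent-3-en-1-yl)-2H,5H-pyrano[4,3-b]pyran-5-one F1.
- 8 is saponified (LiOH, THF/H2O) to 6-(methoxymethoxy)-1-benzofuran-2-carboxylic acid F2 and protodecarboxylated (Cu powder, quinoline, 190 °C) to 6-(methoxymethoxy)-1-benzofuran F3.
- F3 is lithiated at C2 (n-BuLi, THF, −78 °C) and added to the lactone carbonyl of F1; ring opening to the enolate, aldol closure of the side-chain methylene onto the new aryl ketone and dehydration give 12, which is then unmasked by the acid stage of step 5 run on its own.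

Second: step 4. The secondary carbanion of the dianion of 3 may acylate slowly, or partly on oxygen. The fallback sets out from 1, 2 and 8, reverses the order of the two C–C bond formations, and returns at 9:
- The dianion of 1 (LiN(iPr)2, THF, −78 °C) is acylated at its primary 6-methyl carbanion with 8 to give 4-hydroxy-6-{2-[6-(methoxymethoxy)-1-benzofuran-2-yl]-2-oxoethyl}-2H-pyran-2-one F4.
- The doubly activated methylene of F4 is C-prenylated with 2 (NaH, 2 equiv, THF/DMF, 0 °C) to give 9.

Third: step 1. O-alkylation, C3-alkylation, SN2′ attack or dialkylation may compete. The fallback builds the pyrone ring with the side chain already in place, sets out from commercial 2-methylbut-3-en-2-ol, triethyl orthoacetate and methyl acetoacetate, and returns at 3: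
- Johnson–Claisen rearrangement (cat. propionic acid, 140 °C) gives ethyl 5-methylhex-4-enoate F5.
- F5 acylates the dianion of methyl acetoacetate (NaH, then n-BuLi, THF, 0 °C) to give methyl 9-methyl-3,5-dioxodec-8-enoate F6.
- F6 lactonises on heating with 1,8-diazabicyclo[5.4.0]undec-7-ene in toluene to give 3.

Further compounds
F1 | step 5 | 2,2-dimethyl-7-(4-methylpent-3-en-1-yl)-2H,5H-pyrano[4,3-b]pyran-5-one | CC(C)=CCCC1=CC2=C(C=CC(C)(C)O2)C(=O)O1
F2 | step 5 | 6-(methoxymethoxy)-1-benzofuran-2-carboxylic acid | COCOc1ccc2cc(C(=O)O)oc2c1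
F3 | step 5 | 6-(methoxymethoxy)-1-benzofuran | COCOc1ccc2ccoc2c1
F4 | step 4 | 4-hydroxy-6-{2-[6-(methoxymethoxy)-1-benzofuran-2-yl]-2-oxoethyl}-2H-pyran-2-one | COCOc1ccc2cc(C(=O)CC3=CC(O)=CC(=O)O3)oc2c1
F5 | step 1 | ethyl 5-methylhex-4-enoate | CCOC(=O)CCC=C(C)C
F6 | step 1 | methyl 9-methyl-3,5-dioxodec-8-enoate | COC(=O)CC(=O)CC(=O)CCC=C(C)C
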